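## The problem

Target 31 is one open chain that links three units: a methylhydroquinone whose hindered oxygen is methylated, an (E)-trisubstituted alkene lying between a benzylic CH2 and a ketone, and a cyclopentane (ring carbons C1–C5). C1 carries a methyl and the (E)-4-hydroxy-4-methylpent-2-enoyl group; C2 carries a methyl and the 2-oxohex-4-enyl arm. Both are quaternary, both are R, and the two methyls are cis.

These are the only stereocentres, so nothing else in the molecule can relay chirality to them. One must be set absolutely and must then control its neighbour. A ring that ties the C1 carbonyl to the C2 arm is the natural relay, because it holds both on one face.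

Making two adjacent fully substituted carbons is the steric crux; the two alkenes need only geometric control.

Three groups limit the endgame. The β,γ-unsaturated ketone has a doubly activated CH2 and slips into conjugation with base or acid. The γ-hydroxy enone is a Michael acceptor with a tertiary allylic alcohol. The electron-rich phenol is oxidised to a quinone by strong oxidants.

The enabling feature is a map onto citronellol. C2 with its methyl and two-carbon arm is C3 of citronellol with its methyl and C1–C2, and the ring methylenes C3–C5 are citronellol C4–C6. A carbene placed on a carbon attached to citronellol C6 (the future C1) therefore finds the tertiary C–H of the future C2 in a 1,5 relationship.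

## Retrosynthesis

**31 from 30.** Only two Si–O bonds are cut. The phenol is held as a triisopropylsilyl ether and the tertiary alcohol as a triethylsilyl ether, so that fluoride releases both at the end. The forward step must be mild enough to leave the skipped enone where it is.

**30 from 29, and 29 from 19 and 27.** The ketone comes from oxidation of the homoallylic alcohol 29. In 29 the bond between the carbinol carbon and the allylic CH2 is cut, giving aldehyde 19 and an allyl nucleophile 28 made from chloride 27. The neighbouring cut at the alkene (vinyl–benzyl) would need an alkyne carbometalation with an aluminium alkyl, which the enone does not tolerate. A cut at C2–CH2 is impossible at a quaternary carbon. The chosen cut splits the molecule into a C16 core and a C13 arene piece that already holds the (E)-alkene. The forward reaction must attack through the CH2 terminus of the allyl unit, keep the geometry, and choose the aldehyde over the hindered enone. An allylbarium reagent meets all three demands.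

**19 from 18, and 18 from 12 and 16.** Aldehyde 19 is the oxidation product of primary alcohol 18. In 18 the bond between the ketone carbon and the vinyl carbon is cut, leading to lactone 12 and alkenyllithium 17, which is made from iodide 16. The lactone is both the acyl donor and the protecting group of the arm, so one addition unveils the enone and the arm alcohol together. Lactone 12 has no α-hydrogen, so the organolithium can only add. Iodide 16 comes in two steps from alkynol 13 through silyl ether 14.

**12 from 11, and 11 from 9.** The C1–CH3 bond is cut, then the lactone C–O bond. Methylating the open ester would leave only a methyl and a primary alkyl arm on C2 to tell the faces apart, which is a weak bias. In the bicyclic enolate of 11 the outcome is set by ring fusion: a δ-lactone fuses to cyclopentane without strain only in the cis sense. The carbonyl then stays on the face of the arm and the new methyl lands cis to the C2 methyl. Ester 9 needs only desilylation to close to 11 through hydroxy ester 10.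

**9 from 8 (key disconnection).** The ring bond C1–C2, which joins the two future quaternary carbons, is cut back to a carbenoid and a tertiary C–H bond. No other cut of the ring lets a purchased stereocentre become the quaternary carbon directly. The precursor 8 is acyclic, has one stereocentre and no ring. The forward reaction must insert with retention and must outrun a 1,2-hydride shift.

**8 from 6, 5, 2, 3 and 1.** The diazo group is put on saturated ester 6 by deacylative diazo transfer through 7. Ester 6 comes from enoate 5 by hydrogenation. Enoate 5 comes from silyl ether 2 by ozonolysis to aldehyde 4 and Wittig extension with ylide 3. Silyl ether 2 is protected (S)-citronellol 1. The alkene cleavage removes the three carbons of 1 that the target does not need.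

**27 from 26, 25, 24, 23, 22 and 20.** The chloride comes from allylic alcohol 26, and 26 from enal 25. In 25 the alkene is cut by cross-metathesis back to allylarene 24, which fixes the (E)-geometry thermodynamically. Ether 24 comes from phenol 23 and hydroquinone 22. Hydroquinone 22 is made from phenol 20 through quinone 21. In 20 the allyl and methyl groups already flank the oxygen, so the later silylation and methylation cannot go to the wrong oxygen.

## Roads not taken

**Alternative 1:** De Mayo photocycloaddition. The cut removes both exocyclic C–C bonds at the quaternary carbons at once. Forward, the excited chiral dioxinone A2, its enantiomer chosen for the configuration of the target, adds across the tetrasubstituted double bond of 1,2-dimethylcyclopentene A1 to give the tricyclic photoadduct A3. Acetal cleavage and retro-aldol opening of the cyclobutane would then leave an acetyl group on one quaternary carbon and a carboxymethyl group on the other.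
- Merits: both quaternary carbons and their cis relation are made in one step, since a cyclobutane can only fuse cis to the cyclopentane. The alkene is symmetric, so there is no regiochemical question. The core is reached in about half the steps the chosen plan needs.
- Weak points: A1 is achiral, so the absolute configuration rests entirely on which face of A2 reacts, and its acetal tert-butyl group is remote from the reacting carbons. Addition to an unactivated tetrasubstituted alkene is slow and competes with hydrogen abstraction. The acetyl group must still be built up into the γ-hydroxy enone, which the chosen plan gets in one alkenyllithium addition.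
- Comparison: this road is shorter and gets the cis relation for free. The chosen plan sets against it an absolute configuration that is bought and carried over by a stereospecific insertion, and no photochemical scale limit.

**Alternative 2:** Methylalumination and benzyl coupling. The cut is at the trisubstituted alkene: the vinylic methyl bond and the vinyl–benzyl bond. Forward, AlMe3 with Cp2ZrCl2 adds methyl and aluminium syn across terminal alkyne A4, and zerovalent palladium, Pd(PPh3)4, couples the alkenylalane with benzylic chloride A5 to give A6.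
- Merits: the (E)-geometry follows from syn carbometalation and there is no regiochemical ambiguity. On this point it is better than the allyl-metal addition of the chosen plan.
- Weak points: AlMe3 does not tolerate the ketone or the enone, so both carbonyls must travel as silylated carbinols. A6 carries three triethylsilyl ethers and two extra stereocentres of no use. After the coupling come selective triple desilylation, a double oxidation next to an electron-rich arene, and release of the phenol. The plan also leaves open how the quaternary carbons are made.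
- Comparison: the chosen plan sets against it an endgame of three steps after fragment union, with both carbonyl carbons already at or one step from the right oxidation level.

**Alternative 3:** Epoxide ring contraction. The cut is the ring bond between C1 and its methylene neighbour. Forward, a Lewis acid opens epoxide A8 at its tertiary carbon and the ring CH2 on the other epoxide carbon migrates, giving aldehyde A9. A8 comes from cyclohexene A7, whose quaternary carbon is set by a Claisen rearrangement.
- Merits: the second quaternary carbon appears without an enolate alkylation and already carries the acyl carbon as an aldehyde. In this respect it is more direct than the lactone methylation. The migration is stereospecific, anti to the departing oxygen.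
- Weak points: the cis relation of the methyls is decided at the epoxidation. The oxygen must come from the face of the arm, against only a methyl on the other face. That is a weak steric bias, and it would have to be rescued by a hydroxyl-directed epoxidation from a bis-homoallylic position. Hydride shift to the cyclohexanone competes with ring contraction. The absolute configuration needs an asymmetric entry to the Claisen substrate.
- Comparison: the step counts are similar. The chosen plan sets against it ring-fusion control of the second centre in place of a weakly biased epoxidation, and a chiral-pool first centre.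

Key step: step 5

## Route

Remarks on the chemistry:
- Step 5 may give 9 together with its C1 epimer. C1 is epimerisable, is converged in step 6 and becomes planar in step 7, so the material is written as the (1R,2R) ester.
- Enolates and alkoxides formed by deprotonation are treated as forms of the numbered compound. Organometallic reagents generated from a numbered compound have their own number.
- Alcohol 29 is expected as a mixture of carbinol epimers, which converge in step 19.

Step 1
Reactants: 1 (S)-citronellol
Product: 2 (S)-tert-butyl[(3,7-dimethyloct-6-en-1-yl)oxy]dimethylsilane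
Conditions: TBSCl, imidazole, CH2Cl2, 0 °C → rt
Reagents that add atoms: tert-butyldimethylsilyl chloride, CC(C)(C)[Si](C)(C)Cl
Why: Standard silylation of a primary alcohol; the ether masks the future arm oxygen through ozonolysis, enolate and carbenoid chemistry, and the stereocentre is not touched.

Step 2
Reactants: 2 (S)-tert-butyl[(3,7-dimethyloct-6-en-1-yl)oxy]dimethylsilane; 3 methyl (triphenylphosphoranylidene)acetate
Product: 5 methyl (S,E)-8-[(tert-butyldimethylsilyl)oxy]-6-methyloct-2-enoate, via aldehyde 4 (not isolated)
Conditions: O3, CH2Cl2, −78 °C; PPh3, −78 °C → rt; then 3, rt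
Reagents that add atoms: none
Why: Ozonolysis with reductive work-up followed in the same flask by Wittig olefination with a stabilised ylide; the alkene geometry does not matter because the double bond is hydrogenated next.

Step 3
Reactants: 5 methyl (S,E)-8-[(tert-butyldimethylsilyl)oxy]-6-methyloct-2-enoate
Product: 6 methyl (S)-8-[(tert-butyldimethylsilyl)oxy]-6-methyloctanoate
Conditions: H2 (1 atm), Pd/C, EtOAc, rt
Reagents that add atoms: none
Why: Heterogeneous hydrogenation of a conjugated enoate; ethyl acetate as solvent keeps the silyl ether intact.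

Step 4
Reactants: 6 methyl (S)-8-[(tert-butyldimethylsilyl)oxy]-6-methyloctanoate
Product: 8 methyl (S)-8-[(tert-butyldimethylsilyl)oxy]-2-diazo-6-methyloctanoate, via trifluoroacetyl ester 7 (not isolated)
Conditions: LiN(SiMe3)2, THF, −78 °C; CF3CO2CH2CF3; then MsN3, Et3N, H2O, MeCN, rt
Reagents that add atoms: methanesulfonyl azide, CS(=O)(=O)N=[N+]=[N-]
Why: Deacylative (detrifluoroacetylative) Regitz diazo transfer: Claisen-type trifluoroacetylation activates the α-carbon, and the sulfonyl azide then delivers N2 with loss of the trifluoroacetyl group, the usual way to a diazo ester with a single activating group.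

Step 5
Reactants: 8 methyl (S)-8-[(tert-butyldimethylsilyl)oxy]-2-diazo-6-methyloctanoate
Product: 9 methyl (1R,2R)-2-{2-[(tert-butyldimethylsilyl)oxy]ethyl}-2-methylcyclopentane-1-carboxylate
Conditions: Rh2(O2CCMe3)4 (1 mol %), CH2Cl2, −40 °C, slow addition of 8, then → rt
Reagents that add atoms: none
Why: The diazo ester loses N2 on the divalent rhodium carboxylate to give an electrophilic carbenoid at chain carbon C2, which inserts into the C6–H bond through a three-centre, hydride-transfer-like transition state; the closest known reaction type is the dirhodium-catalysed intramolecular C–H insertion of α-alkyl α-diazo esters into tertiary C–H bonds. The cyclopentane closes by 1,5-insertion (new bond C2–C6, ring atoms C2 to C6), the ring size this reaction prefers. The new quaternary centre (C2 of 9) is controlled only by the citronellol stereocentre: the C–C bond forms where the hydrogen leaves, with retention, so (S) in 8 becomes (R) in 9 without any change in spatial arrangement. The ester carbon C1 is not controlled and need not be, because it is epimerisable and becomes planar in step 7. The step needs insertion to beat the 1,2-hydride shift to the (Z)-enoate and needs the tertiary C–H to be chosen; the electron-rich tertiary C–H in the 1,5 position, the bulky electron-releasing pivalate ligands and the low temperature favour this, while other C–H bonds would close four- or six-membered rings. The silyl ether oxygen could reach the carbenoid only through an eight-membered ring, and its neighbouring C–H bonds only through a seven-membered one.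

Step 6
Reactants: 9 methyl (1R,2R)-2-{2-[(tert-butyldimethylsilyl)oxy]ethyl}-2-methylcyclopentane-1-carboxylate
Product: 11 (4aR,7aR)-4a-methyl-4,4a,5,6,7,7a-hexahydrocyclopenta[c]pyran-1(3H)-one, via hydroxy ester 10 (not isolated)
Conditions: TsOH·H2O (cat.), MeOH, rt; evaporate; then DBU, PhMe, 110 °C
Reagents that add atoms: none
Why: Acid methanolysis removes the silyl group and the hydroxy ester closes to the δ-lactone by transesterification; DBU at reflux epimerises any trans ester through its enolate, so both C1 epimers should drain into the cis-fused lactone.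

Step 7
Reactants: 11 (4aR,7aR)-4a-methyl-4,4a,5,6,7,7a-hexahydrocyclopenta[c]pyran-1(3H)-one
Product: 12 (4aR,7aR)-4a,7a-dimethyl-4,4a,5,6,7,7a-hexahydrocyclopenta[c]pyran-1(3H)-one
Conditions: LiN(i-Pr)2, THF, −78 °C; MeI, DMPU, −78 → −20 °C
Reagents that add atoms: iodomethane, CI
Why: Alkylation of a lactone enolate at the ring-fusion carbon. A trans-fused δ-lactone on cyclopentane would need torsion angles at the fusion bond that the flat ester unit cannot reach, so the methyl should bond on the face that keeps the bicycle cis-fused, cis to the C4a methyl, as in additions to the ring-fusion carbon of hydrindenones with an angular methyl. The C4a centre is the controlling element.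

Step 8
Reactants: 13 2-methylbut-3-yn-2-ol
Product: 14 triethyl[(2-methylbut-3-yn-2-yl)oxy]silane
Conditions: TESOTf, 2,6-lutidine, CH2Cl2, 0 °C
Reagents that add atoms: triethylsilyl trifluoromethanesulfonate, CC[Si](CC)(CC)OS(=O)(=O)C(F)(F)F
Why: Silyl triflate silylation of a tertiary alcohol; the ether removes the acidic proton before organometallic steps and can be cleaved later by fluoride.

Step 9
Reactants: 14 triethyl[(2-methylbut-3-yn-2-yl)oxy]silane
Product: 16 (E)-triethyl[(4-iodo-2-methylbut-3-en-2-yl)oxy]silane, via alkenylzirconocene chloride 15 (not isolated)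
Conditions: Cp2Zr(H)Cl, CH2Cl2, rt; then I2, 0 °C
Reagents that add atoms: iodine, II
Why: Hydrozirconation adds Zr–H syn with zirconium on the terminal carbon, away from the bulky carbinol carbon; iodinolysis with retention gives the (E)-alkenyl iodide.

Step 10
Reactants: 16 (E)-triethyl[(4-iodo-2-methylbut-3-en-2-yl)oxy]silane; 12 (4aR,7aR)-4a,7a-dimethyl-4,4a,5,6,7,7a-hexahydrocyclopenta[c]pyran-1(3H)-one
Product: 18 (E)-1-[(1R,2R)-2-(2-hydroxyethyl)-1,2-dimethylcyclopentyl]-4-methyl-4-[(triethylsilyl)oxy]pent-2-en-1-one, via alkenyllithium 17 (not isolated)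
Conditions: 16, t-BuLi (2 equiv), Et2O, −78 °C; then 12, THF, −78 → −40 °C; aq NH4Cl
Reagents that add atoms: none
Why: Iodine–lithium exchange with retention of geometry, then single addition of the alkenyllithium to the lactone; the lithium hemiketalate should persist until work-up, and 12 has no α-hydrogen, so enolisation cannot compete. Work-up releases the enone and the arm alcohol together.

Step 11
Reactants: 18 (E)-1-[(1R,2R)-2-(2-hydroxyethyl)-1,2-dimethylcyclopentyl]-4-methyl-4-[(triethylsilyl)oxy]pent-2-en-1-one
Product: 19 2-{(1R,2R)-1,2-dimethyl-2-[(E)-4-methyl-4-(triethylsilyloxy)pent-2-enoyl]cyclopentyl}acetaldehyde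
Conditions: Dess–Martin periodinane, NaHCO3, CH2Cl2, 0 °C → rt
Reagents that add atoms: none
Why: Dess–Martin oxidation of a primary alcohol under buffered, non-basic conditions; any lactol tautomer of 18 is drained through the open hydroxy ketone.

Step 12
Reactants: 20 2-allyl-6-methylphenol
Product: 22 2-allyl-6-methylbenzene-1,4-diol, via quinone 21 (not isolated)
Conditions: K2NO(SO3)2, KH2PO4, H2O/acetone, 0 °C → rt; then Na2S2O4, H2O/Et2O, rt
Reagents that add atoms: potassium nitrosodisulfonate, [K+].[K+].[O-]S(=O)(=O)N([O])S(=O)(=O)[O-]
Why: Teuber oxidation of a para-unsubstituted 2,6-dialkylphenol to the para-quinone by Fremy's radical, then dithionite reduction to the hydroquinone; the allyl group is inert to both reagents.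

Step 13
Reactants: 22 2-allyl-6-methylbenzene-1,4-diol
Product: 23 2-allyl-6-methyl-4-[(triisopropylsilyl)oxy]phenol
Conditions: TIPSCl, imidazole, DMF, 0 °C → rt
Reagents that add atoms: triisopropylsilyl chloride, CC(C)[Si](Cl)(C(C)C)C(C)C
Why: Silylation with a bulky chloride goes to the hydroxyl that has no ortho substituent; the other hydroxyl is flanked by allyl and methyl.

Step 14
Reactants: 23 2-allyl-6-methyl-4-[(triisopropylsilyl)oxy]phenol
Product: 24 (3-allyl-4-methoxy-5-methylphenoxy)triisopropylsilane
Conditions: MeI, K2CO3, acetone, reflux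
Reagents that add atoms: iodomethane, CI
Why: Williamson ether synthesis on the remaining phenol; an aryl triisopropylsilyl ether tolerates carbonate in an aprotic solvent.

Step 15
Reactants: 24 (3-allyl-4-methoxy-5-methylphenoxy)triisopropylsilane
Product: 25 (E)-4-{2-methoxy-3-methyl-5-[(triisopropylsilyl)oxy]phenyl}-2-methylbut-2-enal
Conditions: methacrolein (excess), second-generation Hoveyda–Grubbs catalyst (5 mol %), CH2Cl2, 40 °C
Reagents that add atoms: methacrolein, CC(=C)C=O
Why: Olefin cross-metathesis of a terminal alkene with an electron-poor 1,1-disubstituted partner; the reaction is reversible and should settle on the more stable (E)-enal.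

Step 16
Reactants: 25 (E)-4-{2-methoxy-3-methyl-5-[(triisopropylsilyl)oxy]phenyl}-2-methylbut-2-enal
Product: 26 (E)-4-{2-methoxy-3-methyl-5-[(triisopropylsilyl)oxy]phenyl}-2-methylbut-2-en-1-ol
Conditions: NaBH4, CeCl3·7H2O, MeOH, 0 °C
Reagents that add atoms: none
Why: Luche 1,2-reduction of an enal; the alkene geometry and the silyl ether are not affected.

Step 17
Reactants: 26 (E)-4-{2-methoxy-3-methyl-5-[(triisopropylsilyl)oxy]phenyl}-2-methylbut-2-en-1-ol
Product: 27 (E)-[3-(4-chloro-3-methylbut-2-en-1-yl)-4-methoxy-5-methylphenoxy]triisopropylsilane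
Conditions: NCS, Me2S, CH2Cl2, −20 → 0 °C
Reagents that add atoms: N-chlorosuccinimide, ClN1C(=O)CCC1=O
Why: Corey–Kim chlorination: the alkoxysulfonium salt is displaced by chloride at the primary carbon, without allylic transposition or loss of geometry.

Step 18
Reactants: 27 (E)-[3-(4-chloro-3-methylbut-2-en-1-yl)-4-methoxy-5-methylphenoxy]triisopropylsilane; 19 2-{(1R,2R)-1,2-dimethyl-2-[(E)-4-methyl-4-(triethylsilyloxy)pent-2-enoyl]cyclopentyl}acetaldehyde
Product: 29 (E)-1-{(1R,2R)-2-[(E)-2-hydroxy-6-{2-methoxy-3-methyl-5-[(triisopropylsilyl)oxy]phenyl}-4-methylhex-4-en-1-yl]-1,2-dimethylcyclopentyl}-4-methyl-4-[(triethylsilyl)oxy]pent-2-en-1-one, via allylbarium chloride 28 (not isolated)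
Conditions: BaI2, lithium biphenylide Li(C12H10) (2 equiv), THF, rt; then 27, −78 °C; then 19, −78 °C; aq NH4Cl
Reagents that add atoms: none
Why: α-Selective carbonyl allylation with an allylbarium reagent: at −78 °C allylbarium species are configurationally stable and bond through the metal-bearing CH2, so the (E)-alkene and the linear connectivity should be kept. The aldehyde is far more reactive than the enone, whose carbonyl and β-carbon both sit next to quaternary carbons.

Step 19
Reactants: 29 (E)-1-{(1R,2R)-2-[(E)-2-hydroxy-6-{2-methoxy-3-methyl-5-[(triisopropylsilyl)oxy]phenyl}-4-methylhex-4-en-1-yl]-1,2-dimethylcyclopentyl}-4-methyl-4-[(triethylsilyl)oxy]pent-2-en-1-one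
Product: 30 (E)-1-{(1R,2R)-2-[(E)-6-{2-methoxy-3-methyl-5-[(triisopropylsilyl)oxy]phenyl}-4-methyl-2-oxohex-4-en-1-yl]-1,2-dimethylcyclopentyl}-4-methyl-4-[(triethylsilyl)oxy]pent-2-en-1-one
Conditions: Dess–Martin periodinane, NaHCO3, CH2Cl2, 0 °C
Reagents that add atoms: none
Why: Dess–Martin oxidation of a homoallylic alcohol; the buffered, non-basic medium is the usual choice for making β,γ-unsaturated ketones without double-bond migration, and the protected phenol is not oxidised.

Step 20
Reactants: 30 (E)-1-{(1R,2R)-2-[(E)-6-{2-methoxy-3-methyl-5-[(triisopropylsilyl)oxy]phenyl}-4-methyl-2-oxohex-4-en-1-yl]-1,2-dimethylcyclopentyl}-4-methyl-4-[(triethylsilyl)oxy]pent-2-en-1-one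
Product: 31 (E)-4-hydroxy-1-{(1R,2R)-2-[(E)-6-(5-hydroxy-2-methoxy-3-methylphenyl)-4-methyl-2-oxohex-4-en-1-yl]-1,2-dimethylcyclopentyl}-4-methylpent-2-en-1-one
Conditions: Bu4NF, AcOH, THF, 0 °C → rt
Reagents that add atoms: none
Why: Fluoride desilylation of the aryl and the tertiary silyl ether; acetic acid buffers the fluoride and the phenoxide so that the skipped enone is not deprotonated.

## Compound list

1 | (S)-citronellol, (S)-3,7-dimethyloct-6-en-1-ol | CC(C)=CCC[C@H](C)CCO | starting material
2 | (S)-tert-butyl[(3,7-dimethyloct-6-en-1-yl)oxy]dimethylsilane | CC(C)=CCC[C@H](C)CCO[Si](C)(C)C(C)(C)C | intermediate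
3 | methyl (triphenylphosphoranylidene)acetate | COC(=O)C=P(c1ccccc1)(c1ccccc1)c1ccccc1 | starting material
4 | (S)-6-[(tert-butyldimethylsilyl)oxy]-4-methylhexanal | O=CCC[C@H](C)CCO[Si](C)(C)C(C)(C)C | intermediate
5 | methyl (S,E)-8-[(tert-butyldimethylsilyl)oxy]-6-methyloct-2-enoate | COC(=O)/C=C/CC[C@H](C)CCO[Si](C)(C)C(C)(C)C | intermediate
6 | methyl (S)-8-[(tert-butyldimethylsilyl)oxy]-6-methyloctanoate | COC(=O)CCCC[C@H](C)CCO[Si](C)(C)C(C)(C)C | intermediate
7 | methyl (6S)-8-[(tert-butyldimethylsilyl)oxy]-6-methyl-2-(trifluoroacetyl)octanoate (C2 unassigned) | COC(=O)C(CCC[C@H](C)CCO[Si](C)(C)C(C)(C)C)C(=O)C(F)(F)F | intermediate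
8 | methyl (S)-8-[(tert-butyldimethylsilyl)oxy]-2-diazo-6-methyloctanoate | COC(=O)C(=[N+]=[N-])CCC[C@H](C)CCO[Si](C)(C)C(C)(C)C | intermediate
9 | methyl (1R,2R)-2-{2-[(tert-butyldimethylsilyl)oxy]ethyl}-2-methylcyclopentane-1-carboxylate | CC(C)(C)[Si](C)(C)OCC[C@@]1(C)CCC[C@H]1C(=O)OC | intermediate
10 | methyl (1R,2R)-2-(2-hydroxyethyl)-2-methylcyclopentane-1-carboxylate | OCC[C@@]1(C)CCC[C@H]1C(=O)OC | intermediate
11 | (4aR,7aR)-4a-methyl-4,4a,5,6,7,7a-hexahydrocyclopenta[c]pyran-1(3H)-one | O1CC[C@@]2(C)CCC[C@H]2C1=O | intermediate
12 | (4aR,7aR)-4a,7a-dimethyl-4,4a,5,6,7,7a-hexahydrocyclopenta[c]pyran-1(3H)-one | O1CC[C@@]2(C)CCC[C@@]2(C)C1=O | intermediate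
13 | 2-methylbut-3-yn-2-ol | CC(C)(O)C#C | starting material
14 | triethyl[(2-methylbut-3-yn-2-yl)oxy]silane | CC[Si](CC)(CC)OC(C)(C)C#C | intermediate
15 | chlorobis(cyclopentadienyl)[(E)-3-methyl-3-(triethylsilyloxy)but-1-en-1-yl]zirconium | CC[Si](CC)(CC)OC(C)(C)/C=C/[Zr](Cl)(C1C=CC=C1)C1C=CC=C1 | intermediate
16 | (E)-triethyl[(4-iodo-2-methylbut-3-en-2-yl)oxy]silane | CC[Si](CC)(CC)OC(C)(C)/C=C/I | intermediate
17 | [(E)-3-methyl-3-(triethylsilyloxy)but-1-en-1-yl]lithium | CC[Si](CC)(CC)OC(C)(C)/C=C/[Li] | intermediate
18 | (E)-1-[(1R,2R)-2-(2-hydroxyethyl)-1,2-dimethylcyclopentyl]-4-methyl-4-[(triethylsilyl)oxy]pent-2-en-1-one | OCC[C@@]1(C)CCC[C@@]1(C)C(=O)/C=C/C(C)(C)O[Si](CC)(CC)CC | intermediate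
19 | 2-{(1R,2R)-1,2-dimethyl-2-[(E)-4-methyl-4-(triethylsilyloxy)pent-2-enoyl]cyclopentyl}acetaldehyde | O=CC[C@@]1(C)CCC[C@@]1(C)C(=O)/C=C/C(C)(C)O[Si](CC)(CC)CC | intermediate
20 | 2-allyl-6-methylphenol | C=CCc1cccc(C)c1O | starting material
21 | 2-allyl-6-methyl-1,4-benzoquinone | C=CCC1=CC(=O)C=C(C)C1=O | intermediate
22 | 2-allyl-6-methylbenzene-1,4-diol | C=CCc1cc(O)cc(C)c1O | intermediate
23 | 2-allyl-6-methyl-4-[(triisopropylsilyl)oxy]phenol | C=CCc1cc(O[Si](C(C)C)(C(C)C)C(C)C)cc(C)c1O | intermediate
24 | (3-allyl-4-methoxy-5-methylphenoxy)triisopropylsilane | C=CCc1cc(O[Si](C(C)C)(C(C)C)C(C)C)cc(C)c1OC | intermediate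
25 | (E)-4-{2-methoxy-3-methyl-5-[(triisopropylsilyl)oxy]phenyl}-2-methylbut-2-enal | O=C/C(C)=C/Cc1cc(O[Si](C(C)C)(C(C)C)C(C)C)cc(C)c1OC | intermediate
26 | (E)-4-{2-methoxy-3-methyl-5-[(triisopropylsilyl)oxy]phenyl}-2-methylbut-2-en-1-ol | OC/C(C)=C/Cc1cc(O[Si](C(C)C)(C(C)C)C(C)C)cc(C)c1OC | intermediate
27 | (E)-[3-(4-chloro-3-methylbut-2-en-1-yl)-4-methoxy-5-methylphenoxy]triisopropylsilane | ClC/C(C)=C/Cc1cc(O[Si](C(C)C)(C(C)C)C(C)C)cc(C)c1OC | intermediate
28 | chloro[(E)-4-{2-methoxy-3-methyl-5-[(triisopropylsilyl)oxy]phenyl}-2-methylbut-2-en-1-yl]barium | Cl[Ba]C/C(C)=C/Cc1cc(O[Si](C(C)C)(C(C)C)C(C)C)cc(C)c1OC | intermediate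
29 | (E)-1-{(1R,2R)-2-[(E)-2-hydroxy-6-{2-methoxy-3-methyl-5-[(triisopropylsilyl)oxy]phenyl}-4-methylhex-4-en-1-yl]-1,2-dimethylcyclopentyl}-4-methyl-4-[(triethylsilyl)oxy]pent-2-en-1-one (carbinol epimers) | COc1c(C)cc(O[Si](C(C)C)(C(C)C)C(C)C)cc1C/C=C(\C)CC(O)C[C@@]1(C)CCC[C@@]1(C)C(=O)/C=C/C(C)(C)O[Si](CC)(CC)CC | intermediate
30 | (E)-1-{(1R,2R)-2-[(E)-6-{2-methoxy-3-methyl-5-[(triisopropylsilyl)oxy]phenyl}-4-methyl-2-oxohex-4-en-1-yl]-1,2-dimethylcyclopentyl}-4-methyl-4-[(triethylsilyl)oxy]pent-2-en-1-one | COc1c(C)cc(O[Si](C(C)C)(C(C)C)C(C)C)cc1C/C=C(\C)CC(=O)C[C@@]1(C)CCC[C@@]1(C)C(=O)/C=C/C(C)(C)O[Si](CC)(CC)CC | intermediate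
31 | (E)-4-hydroxy-1-{(1R,2R)-2-[(E)-6-(5-hydroxy-2-methoxy-3-methylphenyl)-4-methyl-2-oxohex-4-en-1-yl]-1,2-dimethylcyclopentyl}-4-methylpent-2-en-1-one | COc1c(C)cc(O)cc1C/C=C(\C)CC(=O)C[C@@]1(C)CCC[C@@]1(C)C(=O)/C=C/C(C)(C)O | target

## Step count and risks

Total: 20 steps. Longest linear sequence: 12 steps from 1 (steps 1–7, 10, 11, 18, 19, 20). The arene branch (steps 12–17) and the alkenyl iodide branch (steps 8, 9) are shorter.

**Step 5 (key step).** The most likely failure is that the 1,2-hydride shift in the carbenoid to the (Z)-enoate outruns insertion into a C–H bond that will become a quaternary centre.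
Fallback, from aldehyde 4 (isolated after the ozonolysis of 2) back to 9: the carbenoid is placed between two carbonyl groups, where no adjacent hydrogen can shift.
- Homologation of 4 with methyl diazoacetate and SnCl2 gives methyl (S)-8-[(tert-butyldimethylsilyl)oxy]-6-methyl-3-oxooctanoate F1.
- Diazo transfer (MsN3, Et3N) gives methyl (S)-8-[(tert-butyldimethylsilyl)oxy]-2-diazo-6-methyl-3-oxooctanoate F2.
- Rh2(OAc)4 closes the same ring bond by 1,5-insertion with retention, giving methyl (2R)-2-{2-[(tert-butyldimethylsilyl)oxy]ethyl}-2-methyl-5-oxocyclopentane-1-carboxylate F3.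
- The ketone is removed through the enol triflate (NaH, PhNTf2), methyl (R)-5-{2-[(tert-butyldimethylsilyl)oxy]ethyl}-5-methyl-2-{[(trifluoromethyl)sulfonyl]oxy}cyclopent-1-ene-1-carboxylate F4.
- Reduction with Pd(OAc)2, PPh3, HCO2H and Bu3N gives methyl (R)-5-{2-[(tert-butyldimethylsilyl)oxy]ethyl}-5-methylcyclopent-1-ene-1-carboxylate F5, and hydrogenation over Pd/C returns 9.

**Step 7.** The most likely failure is poor facial selectivity. The angular methyl stands perpendicular to the enolate plane, and attack anti to it would give the trans-fused lactone with trans methyls.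
Fallback, from 9 back to 12: the open-chain ester enolate (LiN(i-Pr)2, then MeI) is methylated, where the bulkier silyloxyethyl arm rather than ring fusion steers the electrophile. This gives methyl (1R,2R)-2-{2-[(tert-butyldimethylsilyl)oxy]ethyl}-1,2-dimethylcyclopentane-1-carboxylate F6. Treatment with TsOH in MeOH then closes only the isomer with ester and arm cis to lactone 12. The other isomer stays a hydroxy ester and is separated.

**Step 10.** Three things may go wrong: slow addition to a carbonyl flanked by two quaternary carbons, collapse of the hemiketalate followed by a second addition, or a product that stays as a lactol and resists oxidation.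
Fallback, from 12 back to 18:
- i-Bu2AlH reduces the lactone to (4aR,7aR)-4a,7a-dimethyloctahydrocyclopenta[c]pyran-1-ol F7.
- Excess 17 adds to its open hydroxy aldehyde form, giving (E)-1-[(1R,2R)-2-(2-hydroxyethyl)-1,2-dimethylcyclopentyl]-4-methyl-4-[(triethylsilyl)oxy]pent-2-en-1-ol F8.
- MnO2 oxidises only the allylic alcohol and gives 18.

**Step 18.** The risks are erosion of α-regioselectivity or alkene geometry by equilibration of the allyl metal, Wurtz coupling during barium insertion, and enolisation of 19 followed by intramolecular Michael addition to the enone.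
Fallback, from 27 and 19 back to 30: a sulfonyl-stabilised carbanion fixes the site of attack.
- PhSO2Na in DMF converts 27 into (E)-triisopropyl{4-methoxy-3-methyl-5-[3-methyl-4-(phenylsulfonyl)but-2-en-1-yl]phenoxy}silane F9.
- Lithiation (n-BuLi, −78 °C) and addition to 19 gives the β-hydroxy sulfone F10.
- Dess–Martin oxidation gives the β-keto sulfone F11.
- SmI2 in THF/MeOH at −78 °C removes the sulfonyl group. α-Protonation of the dienolate gives 30 directly, without passing through 29.

**Step 20.** The risk is base-induced migration of the β,γ double bond into conjugation while the tertiary silyl ether is slowly cleaved.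
Fallback, from 29 back to 31: the tertiary alcohol is freed before the sensitive ketone exists.
- HF·pyridine removes only the triethylsilyl group of 29, giving the diol F12.
- Dess–Martin oxidation, which leaves the tertiary alcohol alone, gives the keto alcohol F13.
- A brief treatment with Bu4NF and AcOH at 0 °C cleaves the aryl silyl ether and gives 31.

## Further compounds

F1 | step 5 | methyl (S)-8-[(tert-butyldimethylsilyl)oxy]-6-methyl-3-oxooctanoate | COC(=O)CC(=O)CC[C@H](C)CCO[Si](C)(C)C(C)(C)C
F2 | step 5 | methyl (S)-8-[(tert-butyldimethylsilyl)oxy]-2-diazo-6-methyl-3-oxooctanoate | COC(=O)C(=[N+]=[N-])C(=O)CC[C@H](C)CCO[Si](C)(C)C(C)(C)C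
F3 | step 5 | methyl (2R)-2-{2-[(tert-butyldimethylsilyl)oxy]ethyl}-2-methyl-5-oxocyclopentane-1-carboxylate | COC(=O)C1C(=O)CC[C@]1(C)CCO[Si](C)(C)C(C)(C)C
F4 | step 5 | methyl (R)-5-{2-[(tert-butyldimethylsilyl)oxy]ethyl}-5-methyl-2-{[(trifluoromethyl)sulfonyl]oxy}cyclopent-1-ene-1-carboxylate | COC(=O)C1=C(OS(=O)(=O)C(F)(F)F)CC[C@]1(C)CCO[Si](C)(C)C(C)(C)C
F5 | step 5 | methyl (R)-5-{2-[(tert-butyldimethylsilyl)oxy]ethyl}-5-methylcyclopent-1-ene-1-carboxylate | COC(=O)C1=CCC[C@]1(C)CCO[Si](C)(C)C(C)(C)C
F6 | step 7 | methyl (1R,2R)-2-{2-[(tert-butyldimethylsilyl)oxy]ethyl}-1,2-dimethylcyclopentane-1-carboxylate | CC(C)(C)[Si](C)(C)OCC[C@@]1(C)CCC[C@@]1(C)C(=O)OC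
F7 | step 10 | (4aR,7aR)-4a,7a-dimethyloctahydrocyclopenta[c]pyran-1-ol | O1CC[C@@]2(C)CCC[C@@]2(C)C1O
F8 | step 10 | (E)-1-[(1R,2R)-2-(2-hydroxyethyl)-1,2-dimethylcyclopentyl]-4-methyl-4-[(triethylsilyl)oxy]pent-2-en-1-ol | OCC[C@@]1(C)CCC[C@@]1(C)C(O)/C=C/C(C)(C)O[Si](CC)(CC)CC
F9 | step 18 | (E)-triisopropyl{4-methoxy-3-methyl-5-[3-methyl-4-(phenylsulfonyl)but-2-en-1-yl]phenoxy}silane | COc1c(C)cc(O[Si](C(C)C)(C(C)C)C(C)C)cc1C/C=C(\C)CS(=O)(=O)c1ccccc1
F10 | step 18 | β-hydroxy sulfone: 29 bearing a phenylsulfonyl group on the allylic carbon next to the carbinol | COc1c(C)cc(O[Si](C(C)C)(C(C)C)C(C)C)cc1C/C=C(\C)C(C(O)C[C@@]1(C)CCC[C@@]1(C)C(=O)/C=C/C(C)(C)O[Si](CC)(CC)CC)S(=O)(=O)c1ccccc1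
F11 | step 18 | β-keto sulfone: 30 bearing a phenylsulfonyl group on the carbon between ketone and alkene | COc1c(C)cc(O[Si](C(C)C)(C(C)C)C(C)C)cc1C/C=C(\C)C(C(=O)C[C@@]1(C)CCC[C@@]1(C)C(=O)/C=C/C(C)(C)O[Si](CC)(CC)CC)S(=O)(=O)c1ccccc1
F12 | step 20 | (E)-4-hydroxy-1-{(1R,2R)-2-[(E)-2-hydroxy-6-{2-methoxy-3-methyl-5-[(triisopropylsilyl)oxy]phenyl}-4-methylhex-4-en-1-yl]-1,2-dimethylcyclopentyl}-4-methylpent-2-en-1-one | COc1c(C)cc(O[Si](C(C)C)(C(C)C)C(C)C)cc1C/C=C(\C)CC(O)C[C@@]1(C)CCC[C@@]1(C)C(=O)/C=C/C(C)(C)O
F13 | step 20 | (E)-4-hydroxy-1-{(1R,2R)-2-[(E)-6-{2-methoxy-3-methyl-5-[(triisopropylsilyl)oxy]phenyl}-4-methyl-2-oxohex-4-en-1-yl]-1,2-dimethylcyclopentyl}-4-methylpent-2-en-1-one | COc1c(C)cc(O[Si](C(C)C)(C(C)C)C(C)C)cc1C/C=C(\C)CC(=O)C[C@@]1(C)CCC[C@@]1(C)C(=O)/C=C/C(C)(C)O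
A1 | alternative 1 | 1,2-dimethylcyclopentene | CC1=C(C)CCC1
A2 | alternative 1 | 2-tert-butyl-6-methyl-4H-1,3-dioxin-4-one (one enantiomer; hand of the acetal centre not drawn here or in A3) | CC(C)(C)C1OC(=O)C=C(C)O1
A3 | alternative 1 | cis-anti-cis tricyclic photoadduct (cyclobutane fused to dioxanone and cyclopentane) | CC(C)(C)C1OC(=O)[C@@H]2[C@@]3(C)CCC[C@@]3(C)[C@]2(C)O1
A4 | alternative 2 | tris(triethylsilyl) ether of (E)-1-[(1R,2R)-2-(2-hydroxypent-4-yn-1-yl)-1,2-dimethylcyclopentyl]-4-methylpent-2-ene-1,4-diol, carbinols configured as in A6 | C#CC[C@H](O[Si](CC)(CC)CC)C[C@@]1(C)CCC[C@@]1(C)[C@@H](O[Si](CC)(CC)CC)/C=C/C(C)(C)O[Si](CC)(CC)CC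
A5 | alternative 2 | tert-butyl[3-(chloromethyl)-4-methoxy-5-methylphenoxy]dimethylsilane | COc1c(C)cc(O[Si](C)(C)C(C)(C)C)cc1CCl
A6 | alternative 2 | fully protected carbon skeleton of the target with the (E)-trisubstituted alkene in place | COc1c(C)cc(O[Si](C)(C)C(C)(C)C)cc1C/C=C(\C)C[C@H](O[Si](CC)(CC)CC)C[C@@]1(C)CCC[C@@]1(C)[C@@H](O[Si](CC)(CC)CC)/C=C/C(C)(C)O[Si](CC)(CC)CC
A7 | alternative 3 | (R)-tert-butyl[2-(1,2-dimethylcyclohex-2-en-1-yl)ethoxy]dimethylsilane | CC(C)(C)[Si](C)(C)OCC[C@@]1(C)CCCC=C1C
A8 | alternative 3 | tert-butyl[2-(1,2-dimethyl-7-oxabicyclo[4.1.0]heptan-2-yl)ethoxy]dimethylsilane, oxirane oxygen cis to the silyloxyethyl arm | CC(C)(C)[Si](C)(C)OCC[C@@]1(C)CCC[C@H]2O[C@@]12C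
A9 | alternative 3 | (1R,2R)-2-{2-[(tert-butyldimethylsilyl)oxy]ethyl}-1,2-dimethylcyclopentane-1-carbaldehyde | CC(C)(C)[Si](C)(C)OCC[C@@]1(C)CCC[C@@]1(C)C=O
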